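## Retrosynthetic overview

1. Prostanoid numbering is used (ester carbon C1, ring C8–C12). C9 (ketone), C10 (Br), C11 (H) and C12 (quaternary, carrying oxygen and the octenyl chain) are read as the four carbons of a 2,5-disubstituted 3-bromofuran. The furan oxygen is the future C9 ketone oxygen, and C8 is the carbinol carbon on furan C2. The plan rests on this match.
2. The 7Z C7=C8 alkene is traced back to a 7S alcohol (stereospecific syn-dehydration, last step), and the C12 acetate to the tertiary alcohol.
3. C8–C12 is disconnected by an enantioselective oxa-Piancatelli rearrangement (furan dearomatisation, conrotatory 4π closure). The cyclopentenone is the only ring made, and it forms at the expense of the purchased furan ring.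
4. C8–C9 is disconnected to 3-bromo-5-octenyl-2-furyllithium and an (S)-α-silyloxy aldehyde. The octenyl chain goes on the furan first, because the ester and the carbinol would not tolerate a later furan lithiation. A halogen dance then moves the bromine from furan C2 to C3.
5. The aldehyde comes from (S)-but-3-ene-1,2-diol (C7 from the chiral pool) and methyl hex-5-enoate by cross-metathesis (C5=C6, E).

Key step: step 8

Remark on descriptors: C12 has the same spatial arrangement in 19–21 and in 23. The descriptor changes from S to R only because C8 becomes sp2 and then outranks C11.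

Remark (assumption): the (R)-acid is taken to be the enantiomer that gives the required sense of conrotation. If the sense is the opposite, the (S)-acid is used with no other change.

## Route

Step 1
Reactants: 1 (Z)-oct-2-en-1-ol
Product: 2 (Z)-1-bromooct-2-ene
Conditions: CBr4, PPh3, CH2Cl2, 0 °C
Reagents that add atoms: carbon tetrabromide, BrC(Br)(Br)Br
Why: Appel bromination displaces the oxyphosphonium ion of a primary allylic alcohol in the SN2 mode under neutral conditions, so neither allylic transposition nor Z to E isomerisation should occur.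

Step 2
Reactants: 3 2-bromofuran; 2 (Z)-1-bromooct-2-ene
Product: 5 2-bromo-5-[(Z)-oct-2-en-1-yl]furan, via 5-bromo-2-furyllithium 4 (not isolated)
Conditions: LiN(i-Pr)2, THF, −78 °C; then 2, DMPU, −78 to −20 °C
Reagents that add atoms: none
Why: Deprotonative lithiation removes the only α-hydrogen (C5–H) of 2-bromofuran, and the furyllithium is alkylated by the primary allylic bromide in the SN2 mode (no copper, which would favour SN2'), leaving the Z-alkene untouched.

Step 3
Reactants: 6 (S)-but-3-ene-1,2-diol
Product: 7 (S)-3,4-bis(tert-butyldimethylsilyloxy)but-1-ene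
Conditions: TBSCl, imidazole, DMF, 0 °C to rt
Reagents that add atoms: tert-butyldimethylsilyl chloride, CC(C)(C)[Si](C)(C)Cl
Why: Standard imidazole-promoted silylation of both hydroxyls leaves the purchased stereocentre, the future C7 (S), untouched.

Step 4
Reactants: 7 (S)-3,4-bis(tert-butyldimethylsilyloxy)but-1-ene; 8 methyl hex-5-enoate
Product: 9 methyl (5E,7S)-7,8-bis(tert-butyldimethylsilyloxy)oct-5-enoate
Conditions: 8 (3 equiv), second-generation Hoveyda–Grubbs catalyst (3 mol %), CH2Cl2, 40 °C
Reagents that add atoms: none
Why: Olefin cross-metathesis of an unhindered terminal alkene (in excess) with a hindered allylic silyl ether is a pairing known to favour the cross product and the E-alkene, and C7 is not involved.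

Step 5
Reactants: 9 methyl (5E,7S)-7,8-bis(tert-butyldimethylsilyloxy)oct-5-enoate
Product: 10 methyl (5E,7S)-7-(tert-butyldimethylsilyloxy)-8-hydroxyoct-5-enoate
Conditions: HF·pyridine, pyridine, THF, 0 °C
Reagents that add atoms: none
Why: In selective desilylation with buffered HF·pyridine, the primary silyl ether is cleaved much faster than the hindered secondary allylic one, and the methyl ester is inert.

Step 6
Reactants: 10 methyl (5E,7S)-7-(tert-butyldimethylsilyloxy)-8-hydroxyoct-5-enoate
Product: 11 methyl (5E,7S)-7-(tert-butyldimethylsilyloxy)-8-oxooct-5-enoate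
Conditions: Dess–Martin periodinane, CH2Cl2, 0 °C to rt; used at once
Reagents that add atoms: none
Why: Dess–Martin oxidation runs without base, so the α-silyloxy-β,γ-unsaturated aldehyde should be neither epimerised at C7 nor isomerised into conjugation.

Step 7
Reactants: 5 2-bromo-5-[(Z)-oct-2-en-1-yl]furan; 11 methyl (5E,7S)-7-(tert-butyldimethylsilyloxy)-8-oxooct-5-enoate
Product: 14 methyl (5E,7S)-8-{3-bromo-5-[(Z)-oct-2-en-1-yl]furan-2-yl}-7-(tert-butyldimethylsilyloxy)-8-hydroxyoct-5-enoate (both C8 epimers), via 2-bromo-3-lithio-5-octenylfuran 12 (not isolated), via 3-bromo-2-lithio-5-octenylfuran 13 (not isolated)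
Conditions: 5 (1.3 equiv), LiN(i-Pr)2 (1.25 equiv), THF, −78 °C, 1 h; then 11, −78 °C; AcOH in THF, −78 °C
Reagents that add atoms: none
Why: In this halogen dance followed by carbonyl addition, the amide removes the ring hydrogen next to bromine (the C13 methylene is kinetically far slower at this temperature) to give 12, intermolecular bromine transfer equilibrates 12 to the more stable 13 (lithium flanked by ring oxygen and bromine), as known for 2-bromo-5-alkylfurans, and 13 adds to the aldehyde much faster than to the ester; the new C8 centre forms without control, which is harmless because step 8 erases it, and the cold acidic quench forestalls silyl migration from O7 to O8.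

Step 8
Reactants: 14 methyl (5E,7S)-8-{3-bromo-5-[(Z)-oct-2-en-1-yl]furan-2-yl}-7-(tert-butyldimethylsilyloxy)-8-hydroxyoct-5-enoate; 15 water
Product: 19 methyl (5E,7S)-7-{(1S,5S)-3-bromo-5-hydroxy-5-[(Z)-oct-2-en-1-yl]-2-oxocyclopent-3-en-1-yl}-7-(tert-butyldimethylsilyloxy)hept-5-enoate (7S,8S,12S), via furfuryl oxocarbenium ion 16 (not isolated), via ring hemiketal 17 (not isolated), via dihydroxypentadienyl cation 18 (not isolated)
Conditions: (R)-3,3'-bis(2,4,6-triisopropylphenyl)-1,1'-binaphthyl-2,2'-diyl hydrogen phosphate (20 mol %), H2O (10 equiv), toluene, 70 °C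
Reagents that add atoms: water 15, O
Why: Proposed new method: the acid protonates the C8 hydroxyl, departure of water gives the furan-stabilised cation 16, water 15 is captured at the octenyl-bearing ring carbon (C12) to give hemiketal 17, C–O scission gives the 1,4-dihydroxypentadienyl cation 18, and a thermally allowed conrotatory 4π electrocyclisation followed by proton loss makes C8–C12 and the enone. The closest known reactions are the Lewis-acid Piancatelli rearrangement of 5-alkyl-2-furylcarbinols to trans-4-alkyl-4-hydroxy-5-substituted cyclopentenones and the chiral phosphoric acid catalysed aza-Piancatelli rearrangement with anilines, whereas an enantioselective version with water as the nucleophile is not known. The single ring closes in the pentadienyl-to-cyclopentenyl cation mode (five-membered, electrocyclic), the former furan oxygen ending as the C9 ketone, the oxygen of 15 as the C12 hydroxyl and the bromine on C10. C8 is set relative to C12 by conrotation of the conformer of 18 that holds the C7 chain and the C12 hydroxyl both outward, which places them trans, and the absolute sense (C12) is to be set by the phosphate anion hydrogen-bonded to the two O–H groups of 18, with the resident C7 centre as a second, matched or mismatched, control element. The step needs capture of water at C12 and not at C8, and the substrate secures this because capture at C8 only regenerates 14 (either epimer) reversibly while the electrocyclisation is irreversible, so the material should funnel to 19. Since the C10 bromine and the C7 silyloxy group both retard ionisation, a low-polarity medium with little water, a high catalyst loading and heat are chosen so that the acid is not levelled and the ion pair stays tight.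

Step 9
Reactants: 19 methyl (5E,7S)-7-{(1S,5S)-3-bromo-5-hydroxy-5-[(Z)-oct-2-en-1-yl]-2-oxocyclopent-3-en-1-yl}-7-(tert-butyldimethylsilyloxy)hept-5-enoate
Product: 20 methyl (5E,7S)-7-{(1S,5S)-5-acetoxy-3-bromo-5-[(Z)-oct-2-en-1-yl]-2-oxocyclopent-3-en-1-yl}-7-(tert-butyldimethylsilyloxy)hept-5-enoate
Conditions: Ac2O, Bi(OTf)3 (2 mol %), CH2Cl2, 0 °C
Reagents that add atoms: acetic anhydride, CC(=O)OC(C)=O
Why: Metal triflate catalysed acylation is known to acetylate tertiary alcohols while tolerating silyl ethers, it needs no base that could epimerise C8 or expel the new β-acetate, and ionisation at C12 is disfavoured because that cation would be conjugated with the enone.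

Step 10
Reactants: 20 methyl (5E,7S)-7-{(1S,5S)-5-acetoxy-3-bromo-5-[(Z)-oct-2-en-1-yl]-2-oxocyclopent-3-en-1-yl}-7-(tert-butyldimethylsilyloxy)hept-5-enoate
Product: 21 methyl (5E,7S)-7-{(1S,5S)-5-acetoxy-3-bromo-5-[(Z)-oct-2-en-1-yl]-2-oxocyclopent-3-en-1-yl}-7-hydroxyhept-5-enoate
Conditions: HF·pyridine, THF, 0 °C to rt
Reagents that add atoms: none
Why: Fluoride-mediated desilylation in a mildly acidic medium avoids the enolate chemistry (retro-aldol, E1cB) that a basic fluoride source would trigger, and acetyl migration from O12 to O7 is hindered because the two oxygens lie on opposite faces of a nearly flat ring.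

Step 11
Reactants: 21 methyl (5E,7S)-7-{(1S,5S)-5-acetoxy-3-bromo-5-[(Z)-oct-2-en-1-yl]-2-oxocyclopent-3-en-1-yl}-7-hydroxyhept-5-enoate
Product: 23 methyl (5E,7Z)-7-{(2R)-2-acetoxy-4-bromo-2-[(Z)-oct-2-en-1-yl]-5-oxocyclopent-3-en-1-ylidene}hept-5-enoate (target), via O-alkylisourea 22 (not isolated)
Conditions: DCC, CuCl (20 mol %), toluene, rt to 50 °C, in the dark
Reagents that add atoms: none
Why: In this carbodiimide-mediated syn-dehydration of an aldol, copper-catalysed addition of the C7 hydroxyl to DCC gives 22, whose basic nitrogen removes the acidic C8–H through a six-membered cyclic transition state; in the 7S,8S isomer the conformer with O7 and H8 syn-periplanar eclipses C6 with C9 and H7 with C12, so C6 should end up on the carbonyl side (7Z), and no external base is present to open an E1cB path.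

## Compound list

1 | (Z)-oct-2-en-1-ol | CCCCC/C=C\CO | starting material
2 | (Z)-1-bromooct-2-ene | CCCCC/C=C\CBr | intermediate
3 | 2-bromofuran | Brc1ccco1 | starting material
4 | 5-bromo-2-furyllithium | [Li]c1ccc(Br)o1 | intermediate
5 | 2-bromo-5-[(Z)-oct-2-en-1-yl]furan | CCCCC/C=C\Cc1ccc(Br)o1 | intermediate
6 | (S)-but-3-ene-1,2-diol | OC[C@@H](O)C=C | starting material
7 | (S)-3,4-bis(tert-butyldimethylsilyloxy)but-1-ene | CC(C)(C)[Si](C)(C)OC[C@@H](O[Si](C)(C)C(C)(C)C)C=C | intermediate
8 | methyl hex-5-enoate | C=CCCCC(=O)OC | starting material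
9 | methyl (5E,7S)-7,8-bis(tert-butyldimethylsilyloxy)oct-5-enoate | CC(C)(C)[Si](C)(C)OC[C@@H](O[Si](C)(C)C(C)(C)C)/C=C/CCCC(=O)OC | intermediate
10 | methyl (5E,7S)-7-(tert-butyldimethylsilyloxy)-8-hydroxyoct-5-enoate | OC[C@@H](O[Si](C)(C)C(C)(C)C)/C=C/CCCC(=O)OC | intermediate
11 | methyl (5E,7S)-7-(tert-butyldimethylsilyloxy)-8-oxooct-5-enoate | O=C[C@@H](O[Si](C)(C)C(C)(C)C)/C=C/CCCC(=O)OC | intermediate
12 | 2-bromo-3-lithio-5-[(Z)-oct-2-en-1-yl]furan | CCCCC/C=C\Cc1cc([Li])c(Br)o1 | intermediate
13 | 3-bromo-2-lithio-5-[(Z)-oct-2-en-1-yl]furan | CCCCC/C=C\Cc1cc(Br)c([Li])o1 | intermediate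
14 | C7-silyloxy (3-bromo-5-octenylfuran-2-yl)carbinol, 7S, both C8 epimers | CCCCC/C=C\Cc1cc(Br)c(o1)C(O)[C@@H](O[Si](C)(C)C(C)(C)C)/C=C/CCCC(=O)OC | intermediate
15 | water | O | starting material
16 | furfuryl oxocarbenium ion (as its chiral phosphate ion pair) | CCCCC/C=C\CC1=[O+]C(=C[C@@H](O[Si](C)(C)C(C)(C)C)/C=C/CCCC(=O)OC)C(Br)=C1 | intermediate
17 | 5-hydroxy-2-alkylidene-2,5-dihydrofuran (ring hemiketal) | CCCCC/C=C\CC1(O)OC(=C[C@@H](O[Si](C)(C)C(C)(C)C)/C=C/CCCC(=O)OC)C(Br)=C1 | intermediate
18 | 1,4-dihydroxypentadienyl cation C12–C8 (as its chiral phosphate ion pair) | CCCCC/C=C\CC(=[OH+])C=C(Br)C(O)=C[C@@H](O[Si](C)(C)C(C)(C)C)/C=C/CCCC(=O)OC | intermediate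
19 | trans-2-bromo-4-hydroxy-4-octenyl-5-(1-silyloxyalkenyl)cyclopent-2-enone (7S,8S,12S) | CCCCC/C=C\C[C@@]1(O)C=C(Br)C(=O)[C@H]1[C@@H](O[Si](C)(C)C(C)(C)C)/C=C/CCCC(=O)OC | intermediate
20 | C12 acetate of 19 | CCCCC/C=C\C[C@@]1(OC(C)=O)C=C(Br)C(=O)[C@H]1[C@@H](O[Si](C)(C)C(C)(C)C)/C=C/CCCC(=O)OC | intermediate
21 | C12 acetate, free C7 alcohol (7S,8S,12S) | CCCCC/C=C\C[C@@]1(OC(C)=O)C=C(Br)C(=O)[C@H]1[C@@H](O)/C=C/CCCC(=O)OC | intermediate
22 | O7-(N,N'-dicyclohexylisoureido) derivative of 21 | CCCCC/C=C\C[C@@]1(OC(C)=O)C=C(Br)C(=O)[C@H]1[C@@H](OC(NC2CCCCC2)=NC2CCCCC2)/C=C/CCCC(=O)OC | intermediate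
23 | CNP0295154.2 (5E,7Z,12R,14Z) | CCCCC/C=C\C[C@@]1(OC(C)=O)C=C(Br)C(=O)/C1=C\C=C\CCCC(=O)OC | target

## Step count and risks

Total step count: 11. Longest linear sequence: 9 (steps 3 to 11, from 6).

**Step 8.**
- What may go wrong:
  - ionisation too slow because of the bromine and the neighbouring silyloxy group;
  - hydride migration from C7 to the cationic C8;
  - acid-induced loss of the silyl group;
  - poor sense-of-rotation selectivity if the phosphate and the C7 centre oppose each other.
- A more acidic N-triflyl phosphoramide on the same backbone would be the first variation of conditions.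
- Fallback: catalyst control is given up. Setting out from 14, the rearrangement is run in its known achiral form for 5-alkyl-2-furylcarbinols (ZnCl2, 1 equiv, aqueous dioxane, reflux). C7 is already a single enantiomer, so the two senses of conrotation give diastereomers and not enantiomers. These are 19 and the (7S,8R,12R)-configured trans-cyclopentenone F1, and they are separated by chromatography. The route is rejoined at 19.

**Step 11.**
- What may go wrong:
  - leakage from the cyclic syn pathway into a stepwise E1cB elimination, with erosion of the alkene geometry;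
  - allylic transposition of the activated C7 oxygen.
- Fallback: stereospecificity is abandoned in favour of elimination, separation and photochemical recycling.
  - Setting out from 21, MsCl and Et3N (CH2Cl2, −20 °C) give the C7 mesylate F2.
  - F2 eliminates on warming with Et3N to a mixture of 23 and its 7E isomer F3.
  - The two are separated by chromatography, and F3 is re-equilibrated by long-wavelength irradiation in benzene (E/Z photoisomerisation of the cross-conjugated dienone) and separated again. The route is rejoined at 23.

**Step 9.**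
- What may go wrong:
  - epimerisation at C8;
  - β-elimination of the newly formed acetate through the C8 enol;
  - exchange of silyl for acetyl at O7;
  - no reaction at the hindered tertiary hydroxyl.
- Fallback: the order of the end game is reversed, so that the acetylation is done when C8 no longer bears a hydrogen.
  - Setting out from 19, HF·pyridine gives the 7,12-diol F4.
  - DCC and CuCl engage only the less hindered secondary allylic hydroxyl to give the isourea F5.
  - F5 undergoes the same syn-elimination to the 12-hydroxy 7Z-dienone F6.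
  - Brief treatment of F6 with Ac2O and DMAP in CH2Cl2 acetylates the tertiary alcohol. The route is rejoined at 23.

Further compounds
F1 | step 8 | (7S,8R,12R)-diastereomer of 19 | CCCCC/C=C\C[C@]1(O)C=C(Br)C(=O)[C@@H]1[C@@H](O[Si](C)(C)C(C)(C)C)/C=C/CCCC(=O)OC
F2 | step 11 | C7 methanesulfonate of 21 | CCCCC/C=C\C[C@@]1(OC(C)=O)C=C(Br)C(=O)[C@H]1[C@@H](OS(C)(=O)=O)/C=C/CCCC(=O)OC
F3 | step 11 | 7E isomer of 23 | CCCCC/C=C\C[C@@]1(OC(C)=O)C=C(Br)C(=O)/C1=C/C=C/CCCC(=O)OC
F4 | step 9 | 7,12-diol (7S,8S,12S) | CCCCC/C=C\C[C@@]1(O)C=C(Br)C(=O)[C@H]1[C@@H](O)/C=C/CCCC(=O)OC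
F5 | step 9 | O7-(N,N'-dicyclohexylisoureido) derivative of F4 | CCCCC/C=C\C[C@@]1(O)C=C(Br)C(=O)[C@H]1[C@@H](OC(NC2CCCCC2)=NC2CCCCC2)/C=C/CCCC(=O)OC
F6 | step 9 | 12-hydroxy (5E,7Z)-dienone | CCCCC/C=C\C[C@@]1(O)C=C(Br)C(=O)/C1=C\C=C\CCCC(=O)OC
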